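(The data are simulated for an exercise, noise included.)

Count the loss in amounts, not in percent, because that is where the two earlier runs disagree with a simple rate law.

| setting | cedar | oak | alpha | epsilon |
|---|---|---|---|---|
| substrate | 0.12 M | 0.48 M | 0.24 M | 0.24 M |
| gas phase | 100 mM (held) | 100 mM (held) | 100 mM (held) | 100 mM (held) |
| remark | run made earlier | run made earlier |  |  |
| time |  |  | 30 min | 50 min |

| run | time / min | substrate / % | product / % |
|---|---|---|---|
| cedar | 8.00 | 90.5 | 8.9 |
| cedar | 15.0 | 81.1 | 20.7 |
| cedar | 20.0 | 71.7 | 27.1 |
| cedar | 30.0 | 59.1 | 42.4 |
| cedar | 40.0 | 46.1 | 54.8 |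
| oak | 3.00 | 100.7 | 0 |
| oak | 10.0 | 92.0 | 7.7 |
| oak | 15.0 | 88.2 | 11.1 |
| oak | 25.0 | 80.6 | 19.5 |
| oak | 40.0 | 69.0 | 30.3 |

(scatter of a reading: 1 percentage point)

- at the start none of the gas phase is in solution

1. which of these there is most of at the end, counted by the substrate in it, alpha (product / substrate)
2. which of these there is most of at the end, counted by the substrate in it, epsilon (product / substrate)
3. final amount of the leader among these, as a percentage of the substrate charged, in alpha
4. final amount of the leader among these, as a percentage of the substrate charged, in epsilon

From 8.00 min to 40.0 min cedar loses 1.67 mM min⁻¹ at a mean [substrate] of 0.0820 M. From 10.0 min to 40.0 min oak loses 3.68 mM min⁻¹ at 0.386 M. So oak holds 4.71 times the substrate but runs 2.20 times as fast.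

Put a saturating curve through both points. It reads 0.187 M, the crossing concentration: the [substrate] at which the rate stands at half of its ceiling, read as 5.46 mM min⁻¹. Above the crossing the rate leans toward the ceiling; below it, toward proportion with [substrate].

Now bracket a charge of 0.24 M, whose starting pseudo-first-order constant is 0.0128 min⁻¹. On this curve, falling [substrate] lowers the rate but raises the fractional rate. Holding the rate gives a floor for substrate left, and holding the fractional rate gives a roof. For alpha that is 61.6% to 68.1%. Epsilon's bracket is too wide, so tighten it: integrate to half the charge, reached at 45.7 min, then run on at the rate of that moment. My epsilon product lies between 50% and 53.8%. Oak's 0% product at 3.00 min shows a short delay, which these bounds ignore.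

The forecast also reads “saturation kinetics”, with 5 mM/min and 0.17 M. It calls substrate in alpha at 67% (63% to 71%) and product in epsilon at 52% (48% to 57%), both inside my brackets. The flask gives substrate at 66.6% in alpha and product at 53.1% in epsilon.

    dissolved gas → decomposed reagent (k = 0.120 min⁻¹)
    gas phase ⇌ dissolved gas, rate k2*(csat - [dissolved gas]) (kL = 0.0570 min⁻¹)
    substrate + dissolved gas → product (k = 0.970 M⁻¹ min⁻¹)

At 50.0 min in epsilon, the conversion gives dissolved gas a half-life of 6.3 min, shorter than the 37 min it gives substrate, and dissolved gas, made 1.03 times as fast as used up, stands near a quasi-steady state at 0.0194 M. Epsilon began above the crossing of 0.187 M and stands below it at 0.113 M. For a neighbour of epsilon charged with 0.60 M, the same bracket reads 65.3% to 70.7%. That neighbour keeps 67% of its substrate at 50.0 min, still above the crossing at 0.402 M.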